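**Retrosynthetic overview**
1. Numbering: cycloheptane C1(OAng)–C2(OAc)–C3(OAng)–C4(CH3)–C5–C10–C11(CH3)2; cyclobutane C4–C5–C10–C9; enone bridge C5–C6(=O)–C7=C8(CH3)–C9.
2. Feature: cyclobutane carbon C4 carries the one-carbon branch C3. The four-membered ring is therefore read as a contracted cyclopentanone C5–C4–C3(=O)–C9–C10: a Wolff shift of C9 from C3 to C4 in a 7-diazobicyclo[3.2.1]oct-3-ene-2,6-dione expels C3 as an ester carbon.
3. After the contraction: C4 methylation, C3 ester to vinyl, ring-closing metathesis C2=C3, O1 by allylic oxidation and CBS reduction, O2/O3 by OsO4 anti to O1, then one acetate and two angelates.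
4. Before it: endo Diels–Alder of a 2-silyloxydiene bearing the C10 arm with (E)-pent-3-en-2-one (C7–C8 and C9–C10; arm cis to acetyl), carbenoid cyclopropanation and opening (C4–C5), dehydrogenation, diazo transfer.
5. Ring order: cyclohexene, cyclopentanone bridge, cyclobutane (by contraction), cycloheptene.

Key step: step 8

The enantiomer of the oxazaborolidinium salt of step 3 is chosen to give the (1S,2R,6R) adduct 6. The expected induction rests on the α-C–H···O binding model for acyclic enones.

Step 1
Reactants: 1 2,2-dimethylpent-4-enal; 2 1-(triphenyl-λ5-phosphanylidene)propan-2-one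
Product: 3 (E)-5,5-dimethylocta-3,7-dien-2-one
Conditions: toluene, 110 °C
Reagents that add atoms: none
Why: Wittig olefination of a non-enolisable aldehyde with a stabilised ylide should give the (E)-enone, in which the quaternary C11 leaves no γ-hydrogen.

Step 2
Reactants: 3 (E)-5,5-dimethylocta-3,7-dien-2-one
Product: 4 (E)-[(5,5-dimethylocta-1,3,7-trien-2-yl)oxy]triisopropylsilane
Conditions: i-Pr3SiOTf, Et3N, CH2Cl2, 0 °C
Reagents that add atoms: triisopropylsilyl trifluoromethanesulfonate, CC(C)[Si](OS(=O)(=O)C(F)(F)F)(C(C)C)C(C)C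
Why: Soft enolisation with a silyl triflate and an amine can remove a proton only from the methyl group C7, so a single 2-silyloxy-1,3-diene with retained (E)-geometry is expected.

Step 3
Reactants: 4 (E)-[(5,5-dimethylocta-1,3,7-trien-2-yl)oxy]triisopropylsilane; 5 (E)-pent-3-en-2-one
Product: 6 1-[(1S,2R,6R)-6-methyl-2-(2-methylpent-4-en-2-yl)-4-(triisopropylsilyloxy)cyclohex-3-en-1-yl]ethan-1-one
Conditions: 3,3-diphenyl-1-(2-methylphenyl)tetrahydro-1H,3H-pyrrolo[1,2-c][1,3,2]oxazaborole·HN(SO2CF3)2 (20 mol %, enantiomer giving the (1S,2R,6R) adduct), CH2Cl2, −78 to −40 °C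
Reagents that add atoms: none
Why: In this enantioselective Lewis acid-catalysed Diels–Alder reaction the 2-silyloxy and 4-alkyl groups both direct C7 to the β-carbon C8 and C10 to the α-carbon C9, the endo transition state places the acetyl group cis to the C10 arm (the (E)-dienophile puts the C8 methyl trans to acetyl), and the chiral boron cation shields one face of the bound enone and so sets the absolute configuration at C8, C9 and C10.

Step 4
Reactants: 6 1-[(1S,2R,6R)-6-methyl-2-(2-methylpent-4-en-2-yl)-4-(triisopropylsilyloxy)cyclohex-3-en-1-yl]ethan-1-one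
Product: 8 2-diazo-1-[(1S,2R,6R)-6-methyl-2-(2-methylpent-4-en-2-yl)-4-(triisopropylsilyloxy)cyclohex-3-en-1-yl]ethan-1-one, via trifluoroacetyl diketone 7 (not isolated)
Conditions: LiN(SiMe3)2, THF, −78 °C; CF3CO2CH2CF3; then MeSO2N3, Et3N, H2O, MeCN, 23 °C
Reagents that add atoms: methanesulfonyl azide, CS(=O)(=O)N=[N+]=[N-]; 2,2,2-trifluoroethyl trifluoroacetate (atoms in 7 only), O=C(OCC(F)(F)F)C(F)(F)F
Why: In this detrifluoroacetylative (Regitz-type) diazo transfer the amide base removes a proton from the open methyl group C4 faster than from the flanked methine C9, so the cis C9/C10 relation and the silyl enol ether are kept while the activated 1,3-diketone hands its CF3CO group to the sulfonyl azide.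

Step 5
Reactants: 8 2-diazo-1-[(1S,2R,6R)-6-methyl-2-(2-methylpent-4-en-2-yl)-4-(triisopropylsilyloxy)cyclohex-3-en-1-yl]ethan-1-one
Product: 10 (1S,4R,5S,8R)-4-methyl-8-(2-methylpent-4-en-2-yl)bicyclo[3.2.1]octane-2,6-dione, via siloxycyclopropane 9 (not isolated)
Conditions: Rh2(OAc)4 (1 mol %), CH2Cl2, 23 °C, slow addition; then HF·pyridine, 0 °C
Reagents that add atoms: none
Why: Intramolecular rhodium-carbenoid cyclopropanation of the electron-rich C5=C6 silyl enol ether by the axial C9 side chain, followed by fluoride opening of the donor–acceptor cyclopropane at C4–C6, should form C4–C5 under neutral conditions that never deprotonate C9, and C5 is set with the C3–C4 bridge cis to the C10 arm because the carbenoid reaches only the ring face that carries C3.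

Step 6
Reactants: 10 (1S,4R,5S,8R)-4-methyl-8-(2-methylpent-4-en-2-yl)bicyclo[3.2.1]octane-2,6-dione
Product: 11 (1S,5R,8R)-4-methyl-8-(2-methylpent-4-en-2-yl)bicyclo[3.2.1]oct-3-ene-2,6-dione
Conditions: IBX (2-iodoxybenzoic acid), DMSO, 70 °C
Reagents that add atoms: none
Why: IBX dehydrogenation through the enol can act only on C6/C7–C8, because the sole enolisable neighbour of C3 is C4 and a C4=C5 alkene would lie at a bridgehead, and the step removes the auxiliary C8 stereocentre.

Step 7
Reactants: 11 (1S,5R,8R)-4-methyl-8-(2-methylpent-4-en-2-yl)bicyclo[3.2.1]oct-3-ene-2,6-dione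
Product: 13 (1R,5R,8S)-7-diazo-4-methyl-8-(2-methylpent-4-en-2-yl)bicyclo[3.2.1]oct-3-ene-2,6-dione, via trifluoroacetyl trione 12 (not isolated)
Conditions: LiN(SiMe3)2, THF, −78 °C; CF3CO2CH2CF3; then MeSO2N3, Et3N, H2O, MeCN, 23 °C
Reagents that add atoms: methanesulfonyl azide, CS(=O)(=O)N=[N+]=[N-]; 2,2,2-trifluoroethyl trifluoroacetate (atoms in 12 only), O=C(OCC(F)(F)F)C(F)(F)F
Why: Detrifluoroacetylative diazo transfer under kinetic control should work because the lithium amide bound to O3 removes a C4 proton faster than the remote γ-methyl proton of the enone, C5 and C9 are bridgeheads that cannot enolise, and equilibrating alkoxide conditions that would favour the dienolate are avoided.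

Step 8
Reactants: 13 (1R,5R,8S)-7-diazo-4-methyl-8-(2-methylpent-4-en-2-yl)bicyclo[3.2.1]oct-3-ene-2,6-dione
Product: 15 methyl (1R,5S,6R,7S)-4-methyl-7-(2-methylpent-4-en-2-yl)-2-oxobicyclo[3.1.1]hept-3-ene-6-carboxylate, via ketene 14 (not isolated)
Conditions: blue LEDs (450 nm), MeOH, 20 °C, N2 atmosphere
Reagents that add atoms: methanol, CO
Why: Light absorbed by the long-wavelength n–π* band of the diazo ketone, which the ring holds in the s-Z geometry, expels N2 while the C3–C9 bond shifts to C4, and ketene 14 adds methanol at C3 to give an ester enol that tautomerises to 15. The closest known reaction type is the photochemical Wolff ring contraction of cyclic and bridged α-diazo cyclopentanones to cyclobutanecarboxylic esters. The cyclobutane C4–C5–C10–C9 is closed by this 1,2-shift, that is by contraction of the five-membered ring C5–C4–C3–C9–C10 with C3 pushed out as the ester carbon, not by an end-to-end cyclisation. C9 migrates with retention and C5 and C10 are untouched, while the new centre C4 is set by protonation of the enol on the face syn to the flat enone bridge because the C10 tert-alkyl arm covers the other face (step 10 renews C4 from the same face). The step needs migration to beat carbene trapping and the other chromophores to stay dark: C9 is the only group on C3 that can migrate, a hydride shift from C5 would create a bridgehead alkene, the enone and the β,γ-unsaturated C3 ketone do not absorb at 450 nm, and methanol as solvent intercepts the ketene before it can meet the terminal alkene.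

Step 9
Reactants: 15 methyl (1R,5S,6R,7S)-4-methyl-7-(2-methylpent-4-en-2-yl)-2-oxobicyclo[3.1.1]hept-3-ene-6-carboxylate
Product: 16 silyl dienol ether of 15 with C6(OSiMe2t-Bu)=C7 and exocyclic C8=CH2
Conditions: t-BuMe2SiOTf, Et3N, CH2Cl2, 0 °C
Reagents that add atoms: tert-butyldimethylsilyl trifluoromethanesulfonate, CC(C)(C)[Si](C)(C)OS(=O)(=O)C(F)(F)F
Why: Silyl dienol ether formation masks the enone, since after O-silylation only the C8 methyl group can lose a proton (C5 is a bridgehead), which removes the acidic γ-hydrogens and the electrophilic carbonyl for steps 10 to 13 without creating a stereocentre.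

Step 10
Reactants: 16 silyl dienol ether of 15
Product: 17 C4-methylated ester with the methyl group syn to the diene bridge and CO2Me cis to the C10 arm
Conditions: LiN(i-Pr)2, THF, −78 °C; MeI, DMPU, −78 to 0 °C
Reagents that add atoms: iodomethane, CI
Why: In this ester enolate alkylation the planar exocyclic enolate at C4 is covered on its lower face by the C10 tert-alkyl arm, so iodomethane should enter from the face syn to the diene bridge and fix the quaternary centre C4 with C3 cis to C11 on the cyclobutane.

Step 11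
Reactants: 17 C4-methylated ester
Product: 18 primary alcohol C4–CH2OH
Conditions: LiAlH4, Et2O, 0 °C
Reagents that add atoms: none
Why: Hydride reduction of the neopentyl ester gives the primary alcohol, and the silyl dienol ether and the isolated alkene are inert to LiAlH4.

Step 12
Reactants: 18 primary alcohol C4–CH2OH
Product: 19 aldehyde C4–CHO
Conditions: (n-Pr4N)RuO4 (5 mol %), N-methylmorpholine N-oxide, 4 Å MS, CH2Cl2, 23 °C
Reagents that add atoms: none
Why: The Ley–Griffith oxidation runs under neutral conditions, stops at the non-enolisable aldehyde and spares the acid-labile silyl dienol ether.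

Step 13
Reactants: 19 aldehyde C4–CHO
Product: 20 C4-vinyl compound (C3H=CH2) with the silyl dienol ether intact
Conditions: Ph3PCH3Br, KOt-Bu, THF, 0 to 23 °C
Reagents that add atoms: methyltriphenylphosphonium bromide, C[P+](c1ccccc1)(c1ccccc1)c1ccccc1.[Br-]
Why: Wittig methylenation of an aldehyde without α-hydrogen cannot epimerise C4, and the only other carbonyl group is still masked.

Step 14
Reactants: 20 C4-vinyl silyl dienol ether
Product: 21 6-ethenyl-4,6-dimethyl-7-(2-methylpent-4-en-2-yl)bicyclo[3.1.1]hept-3-en-2-one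
Conditions: 1 M HCl, THF, 23 °C
Reagents that add atoms: none
Why: Acid hydrolysis of the silyl dienol ether under equilibrating conditions returns the conjugated enone by net protonation of the exocyclic CH2 group.

Step 15
Reactants: 21 6-ethenyl-4,6-dimethyl-7-(2-methylpent-4-en-2-yl)bicyclo[3.1.1]hept-3-en-2-one
Product: 22 tricyclic dienone with the C2=C3 cycloheptene closed and C1 as CH2
Conditions: second-generation Grubbs catalyst RuCl2(=CHPh)(PCy3)(H2IMes) (5 mol %), CH2Cl2 (2 mM), 40 °C
Reagents that add atoms: none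
Why: Ring-closing metathesis should succeed because the two monosubstituted alkenes are held cis on the cyclobutane (C3 on C4, C11 on C10), the seven-membered ring allows only the Z alkene, and the trisubstituted electron-poor enone alkene takes no part.

Step 16
Reactants: 22 tricyclic dienone
Product: 23 C1 allylic alcohol (both C1 epimers expected and carried on together)
Conditions: SeO2 (0.5 equiv), t-BuOOH, CH2Cl2, 23 to 40 °C
Reagents that add atoms: selenium dioxide, O=[Se]=O; tert-butyl hydroperoxide, CC(C)(C)OO
Why: In the selenium dioxide allylic oxidation (ene reaction, then [2,3]-sigmatropic shift) C1 holds the only allylic hydrogens of the C2=C3 alkene because C4 is quaternary, so oxygen returns to C1 without transposition while the electron-poor C7=C8 alkene reacts far more slowly.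

Step 17
Reactants: 23 C1 allylic alcohol
Product: 24 bis-enone with C1=O conjugated to C2=C3 beside the C6 enone
Conditions: Dess–Martin periodinane, CH2Cl2, 23 °C
Reagents that add atoms: none
Why: Dess–Martin oxidation converges both C1 epimers on one ketone so that C1 can be set afresh under reagent control.

Step 18
Reactants: 24 bis-enone
Product: 25 mono-masked enone with C6(OSiMe3)=C7 and C8=CH2 and the C1 ketone free
Conditions: Me3SiOTf, Et3N, CH2Cl2, 0 °C
Reagents that add atoms: trimethylsilyl trifluoromethanesulfonate, C[Si](C)(C)OS(=O)(=O)C(F)(F)F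
Why: Silyl dienol ether formation is chemoselective because the C1 enone has no enolisable hydrogen (C11 and C4 are quaternary), so only the C6 enone is masked and C1 remains the sole ketone.

Step 19
Reactants: 25 mono-masked enone
Product: 27 (1R)-allylic alcohol with the C6 enone restored, via catechol borate 26 (not isolated)
Conditions: (S)-1-methyl-3,3-diphenyltetrahydro-1H,3H-pyrrolo[1,2-c][1,3,2]oxazaborole (20 mol %), catecholborane, toluene, −78 °C; then 1 M HCl, THF, 0 °C
Reagents that add atoms: catecholborane (atoms in 26 only), B1Oc2ccccc2O1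
Why: In the Corey–Bakshi–Shibata reduction the two faces of the C1 ketone differ only by remote groups, so the catalyst decides: with quaternary C11 as the large and the C2 vinyl carbon as the small substituent the (S)-catalyst should give the (R)-alcohol, and the acidic work-up cleaves both the borate and the trimethylsilyl dienol ether.

Step 20
Reactants: 27 (1R)-allylic alcohol
Product: 28 C1,C2,C3-triol with O2 and O3 cis to each other and trans to O1
Conditions: OsO4 (2 mol %), N-methylmorpholine N-oxide, acetone/H2O, 0 °C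
Reagents that add atoms: N-methylmorpholine N-oxide, C[N+]1([O-])CCOCC1; water, O
Why: Upjohn dihydroxylation should take the electron-richer C2=C3 alkene rather than the enone, and the syn addition from the face anti to the allylic C1 hydroxyl group sets C2 and C3.

Step 21
Reactants: 28 C1,C2,C3-triol
Product: 29 C2 monoacetate
Conditions: Ac2O (1.0 equiv), pyridine, CH2Cl2, −20 °C
Reagents that add atoms: acetic anhydride, CC(=O)OC(C)=O
Why: Sterically selective acylation should pick O2, since O1 and O3 are both neopentyl (next to C11 and C4), and acyl migration away from the least hindered oxygen is not favoured.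

Step 22
Reactants: 29 C2 monoacetate; 30 angelic acid ((Z)-2-methylbut-2-enoic acid)
Product: 32 target CNP0335415.1 (C1 and C3 angelates with C2 acetate), via mixed anhydride 31 (not isolated)
Conditions: 30, 2,4,6-Cl3C6H2COCl, Et3N, toluene, 23 °C; then 29, 80 °C
Reagents that add atoms: 2,4,6-trichlorobenzoyl chloride (atoms in 31 only), O=C(Cl)c1c(Cl)cc(Cl)cc1Cl
Why: Yamaguchi-type mixed-anhydride esterification run without a nucleophilic catalyst acylates hindered secondary alcohols on heating and avoids the addition–elimination path that would turn the (Z)-angelate into the (E)-tiglate, so both remaining hydroxyl groups are esterified in one operation.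

**Compound list**
1 | 2,2-dimethylpent-4-enal | C=CCC(C)(C)C=O | starting material
2 | 1-(triphenyl-λ5-phosphanylidene)propan-2-one | CC(=O)C=P(c1ccccc1)(c1ccccc1)c1ccccc1 | starting material
3 | (E)-5,5-dimethylocta-3,7-dien-2-one | CC(=O)/C=C/C(C)(C)CC=C | intermediate
4 | (E)-[(5,5-dimethylocta-1,3,7-trien-2-yl)oxy]triisopropylsilane | C=C(O[Si](C(C)C)(C(C)C)C(C)C)/C=C/C(C)(C)CC=C | intermediate
5 | (E)-pent-3-en-2-one | C/C=C/C(C)=O | starting material
6 | 1-[(1S,2R,6R)-6-methyl-2-(2-methylpent-4-en-2-yl)-4-(triisopropylsilyloxy)cyclohex-3-en-1-yl]ethan-1-one (acetyl cis to arm, trans to methyl) | CC(=O)[C@@H]1[C@H](C(C)(C)CC=C)C=C(O[Si](C(C)C)(C(C)C)C(C)C)C[C@H]1C | intermediate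
7 | 4,4,4-trifluoro-1-(cyclohexenyl of 6)butane-1,3-dione | O=C(CC(=O)[C@@H]1[C@H](C(C)(C)CC=C)C=C(O[Si](C(C)C)(C(C)C)C(C)C)C[C@H]1C)C(F)(F)F | intermediate
8 | 2-diazo-1-[(1S,2R,6R)-6-methyl-2-(2-methylpent-4-en-2-yl)-4-(triisopropylsilyloxy)cyclohex-3-en-1-yl]ethan-1-one | [N-]=[N+]=CC(=O)[C@@H]1[C@H](C(C)(C)CC=C)C=C(O[Si](C(C)C)(C(C)C)C(C)C)C[C@H]1C | intermediate
9 | tricyclic siloxycyclopropane (cyclopropane C4–C5–C6, OSi(i-Pr)3 on C6, C3 ketone) | O=C1[C@H]2[C@H]3[C@@H](C(C)(C)CC=C)[C@@H]1[C@H](C)C[C@@]23O[Si](C(C)C)(C(C)C)C(C)C | intermediate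
10 | (1S,4R,5S,8R)-4-methyl-8-(2-methylpent-4-en-2-yl)bicyclo[3.2.1]octane-2,6-dione (arm syn to the two-carbon bridge) | C=CCC(C)(C)[C@@H]1[C@H]2C(=O)C[C@@H](C)[C@@H]1C(=O)C2 | intermediate
11 | (1S,5R,8R)-4-methyl-8-(2-methylpent-4-en-2-yl)bicyclo[3.2.1]oct-3-ene-2,6-dione | C=CCC(C)(C)[C@@H]1[C@H]2C(=O)C=C(C)[C@@H]1C(=O)C2 | intermediate
12 | 7-(trifluoroacetyl) derivative of 11 (C4 enolised, no fixed configuration) | C=CCC(C)(C)[C@@H]1[C@H]2C(=O)C=C(C)[C@@H]1C(=O)C2C(=O)C(F)(F)F | intermediate
13 | (1R,5R,8S)-7-diazo-4-methyl-8-(2-methylpent-4-en-2-yl)bicyclo[3.2.1]oct-3-ene-2,6-dione | C=CCC(C)(C)[C@@H]1[C@H]2C(=O)C=C(C)[C@@H]1C(=O)C2=[N+]=[N-] | intermediate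
14 | bicyclo[3.1.1]heptenone with ketene C4=C3=O | C=CCC(C)(C)[C@@H]1[C@H]2C(=O)C=C(C)[C@@H]1C2=C=O | intermediate
15 | methyl (1R,5S,6R,7S)-4-methyl-7-(2-methylpent-4-en-2-yl)-2-oxobicyclo[3.1.1]hept-3-ene-6-carboxylate (ester and arm both anti to the enone bridge) | C=CCC(C)(C)[C@@H]1[C@H]2C(=O)C=C(C)[C@@H]1[C@H]2C(=O)OC | intermediate
16 | tert-butyldimethylsilyl dienol ether of 15 (C6(OSi)=C7, C8=CH2) | C=CCC(C)(C)[C@@H]1[C@H]2C(O[Si](C)(C)C(C)(C)C)=CC(=C)[C@@H]1[C@H]2C(=O)OC | intermediate
17 | C4-methylated ester (CH3 syn to the diene bridge, CO2Me cis to the arm) | C=CCC(C)(C)[C@@H]1[C@H]2C(O[Si](C)(C)C(C)(C)C)=CC(=C)[C@@H]1[C@@]2(C)C(=O)OC | intermediate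
18 | primary alcohol C4–CH2OH | C=CCC(C)(C)[C@@H]1[C@H]2C(O[Si](C)(C)C(C)(C)C)=CC(=C)[C@@H]1[C@@]2(C)CO | intermediate
19 | aldehyde C4–CHO | C=CCC(C)(C)[C@@H]1[C@H]2C(O[Si](C)(C)C(C)(C)C)=CC(=C)[C@@H]1[C@@]2(C)C=O | intermediate
20 | C4-vinyl silyl dienol ether | C=CCC(C)(C)[C@@H]1[C@H]2C(O[Si](C)(C)C(C)(C)C)=CC(=C)[C@@H]1[C@@]2(C)C=C | intermediate
21 | 6-ethenyl-4,6-dimethyl-7-(2-methylpent-4-en-2-yl)bicyclo[3.1.1]hept-3-en-2-one (vinyl and arm cis on the cyclobutane) | C=CCC(C)(C)[C@@H]1[C@H]2C(=O)C=C(C)[C@@H]1[C@@]2(C)C=C | intermediate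
22 | tricyclic dienone (C2=C3 cycloheptene, C1H2, C6 enone) | C1C=C[C@@]2(C)[C@@H]3C(=O)C=C(C)[C@H]2[C@@H]3C1(C)C | intermediate
23 | C1 allylic alcohol, both C1 epimers | OC1C=C[C@@]2(C)[C@@H]3C(=O)C=C(C)[C@H]2[C@@H]3C1(C)C | intermediate
24 | bis-enone (C1=O/C2=C3 and C6=O/C7=C8) | O=C1C=C[C@@]2(C)[C@@H]3C(=O)C=C(C)[C@H]2[C@@H]3C1(C)C | intermediate
25 | C6 trimethylsilyl dienol ether of 24 | O=C1C=C[C@@]2(C)[C@@H]3C(O[Si](C)(C)C)=CC(=C)[C@H]2[C@@H]3C1(C)C | intermediate
26 | catechol borate of the (1R)-alcohol, dienol ether intact | c1ccc2OB(O[C@@H]3C=C[C@@]4(C)[C@@H]5C(O[Si](C)(C)C)=CC(=C)[C@H]4[C@@H]5C3(C)C)Oc2c1 | intermediate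
27 | (1R)-allylic alcohol with C6 enone | O[C@@H]1C=C[C@@]2(C)[C@@H]3C(=O)C=C(C)[C@H]2[C@@H]3C1(C)C | intermediate
28 | triol (O2, O3 cis; O1 trans to O2) | O[C@@H]1[C@@H](O)[C@@H](O)[C@@]2(C)[C@@H]3C(=O)C=C(C)[C@H]2[C@@H]3C1(C)C | intermediate
29 | C2 monoacetate of 28 | O[C@@H]1[C@@H](OC(C)=O)[C@@H](O)[C@@]2(C)[C@@H]3C(=O)C=C(C)[C@H]2[C@@H]3C1(C)C | intermediate
30 | angelic acid, (Z)-2-methylbut-2-enoic acid | C/C=C(/C)C(=O)O | starting material
31 | angelic 2,4,6-trichlorobenzoic anhydride | C/C=C(/C)C(=O)OC(=O)c1c(Cl)cc(Cl)cc1Cl | intermediate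
32 | CNP0335415.1 | C/C=C(/C)C(=O)O[C@@H]1[C@@H](OC(C)=O)[C@@H](OC(=O)/C(C)=C\C)[C@@]2(C)[C@@H]3C(=O)C=C(C)[C@H]2[C@@H]3C1(C)C | target

Total step count: 22. Longest linear sequence: 22 steps (from 1).

**Steps most likely to fail**

First, step 8. Capture of the carbene by methanol (O–H insertion), or sensitised rearrangement of the β,γ-unsaturated ketone, may outrun the strained five-to-four contraction. The fallback keeps the same C9 shift but makes it ionic, and it sets out from 11. Kinetic enolate bromination (LiN(SiMe3)2, THF, −78 °C; N-bromosuccinimide) should give the 7-bromo dione F1. Bromine should sit on the face syn to the enone bridge because the arm covers the other face. NaOMe in MeOH at 0 °C then adds to the non-enolisable C3 ketone, and a quasi-Favorskii (semibenzilic) shift moves C9 to C4 with inversion, giving the C4-epimeric ester F2. Silylation as in step 9 gives its silyl dienol ether F3. Enolisation and methylation as in step 10 planarise C4, so the path comes back to the route at 17.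

Second, step 3. Slow bond formation at the neopentyl diene terminus may let a stepwise Mukaiyama–Michael path or protodesilylation of the diene compete, with loss of the cis (endo) relation and of facial selectivity. The fallback replaces catalyst control by a covalently bound auxiliary and sets out from 4. (R)-4-benzyloxazolidin-2-one is N-acylated (n-BuLi; (E)-but-2-enoyl chloride) to the crotonoyl imide F4. Its Et2AlCl chelate, locked s-cis with the benzyl group covering one face, should add 4 in an endo Diels–Alder reaction to give the imide adduct F5. MeONHMe·HCl with AlMe3 gives the Weinreb amide F6, and MeMgBr (Weinreb ketone synthesis) comes back to the route at 6.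

Third, step 16. A sluggish ene attack on the hindered ring alkene may leave time for oxidation of the C8 methyl group or for over-oxidation. The fallback oxidises the C1–H bond before ring closure, on the open terminal alkene, and sets out from 21. Pd(OAc)2 with 1,2-bis(phenylsulfinyl)ethane, benzoquinone and AcOH in dioxane at 45 °C (allylic C–H acetoxylation through a π-allyl complex of divalent palladium) can act only on the arm, because the C4 vinyl group has no allylic hydrogen. It should give the branched allylic acetate F7. Ring-closing metathesis as in step 15 gives the cycloheptenyl acetate F8, and K2CO3 in MeOH comes back to the route at 23.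

**Further compounds**
F1 | step 8 | 7-bromo-4-methyl-8-(2-methylpent-4-en-2-yl)bicyclo[3.2.1]oct-3-ene-2,6-dione, Br syn to the enone bridge | C=CCC(C)(C)[C@@H]1[C@H]2C(=O)C=C(C)[C@@H]1C(=O)[C@@H]2Br
F2 | step 8 | C4 epimer of 15 (ester syn to the enone bridge) | C=CCC(C)(C)[C@@H]1[C@H]2C(=O)C=C(C)[C@@H]1[C@@H]2C(=O)OC
F3 | step 8 | tert-butyldimethylsilyl dienol ether of F2 | C=CCC(C)(C)[C@@H]1[C@H]2C(O[Si](C)(C)C(C)(C)C)=CC(=C)[C@@H]1[C@@H]2C(=O)OC
F4 | step 3 | (R)-4-benzyl-3-[(E)-but-2-enoyl]oxazolidin-2-one | C/C=C/C(=O)N1[C@H](Cc2ccccc2)COC1=O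
F5 | step 3 | N-acyl oxazolidinone Diels–Alder adduct (ring stereocentres as in 6) | O=C([C@@H]1[C@H](C(C)(C)CC=C)C=C(O[Si](C(C)C)(C(C)C)C(C)C)C[C@H]1C)N1[C@H](Cc2ccccc2)COC1=O
F6 | step 3 | N-methoxy-N-methyl amide (ring stereocentres as in 6) | CON(C)C(=O)[C@@H]1[C@H](C(C)(C)CC=C)C=C(O[Si](C(C)C)(C(C)C)C(C)C)C[C@H]1C
F7 | step 16 | C1-acetoxy derivative of 21 (branched allylic acetate, both C1 epimers) | C=CC(OC(C)=O)C(C)(C)[C@@H]1[C@H]2C(=O)C=C(C)[C@@H]1[C@@]2(C)C=C
F8 | step 16 | acetate of 23 (both C1 epimers) | CC(=O)OC1C=C[C@@]2(C)[C@@H]3C(=O)C=C(C)[C@H]2[C@@H]3C1(C)C
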